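Ring numbering: C1 (heptenyl), C2 (carboxamide), C3 (pentyl), C4=C5, C6 (carboxamide). C6 is a carboxyl α-carbon bonded to vinylic C5, so C4=C5 can come from a terminal alkyne on C3 whose end carbon is attacked by a ketene acetal at C6.
Retrosynthesis: cut both amide C–N bonds (dimethyl ester), then ring bond C5–C6, then chain bond C1–C2 (Ireland–Claisen, which also makes the E-heptenyl alkene), the ester C–O bond, and C2–C3 (malonate alkylation).
Forward: (S)-3-ethynyloctanoic acid (C3 and C2) is esterified with an (R,E)-allylic alcohol made by cross-metathesis; the rearrangement joins C1 to C2; oxidation and methylation give the open-chain diester; O-silylation at C6 and the tungsten-catalysed 6-endo closure form the only ring; aminolysis finishes the route.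
Stereochemistry: C3 comes from (S)-oct-1-yn-3-ol by SN2 inversion; C1 and C2 come from (R)-oct-1-en-3-ol by chirality transfer through the chair Ireland–Claisen transition state with a Z(O) ketene acetal; C6 is set in the ring closure, trans to heptenyl (allylic strain, and the more stable, epimerisable position).
Key step: step 10

Remark: (3S)-oct-1-yn-3-ol, (3R)-oct-1-en-3-ol and the silyl ether of but-3-en-1-ol are taken as purchased, the two alcohols enantiopure; the ring numbering above is also used for the open-chain intermediates.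

Step 1
Reactants: 1 (3S)-oct-1-yn-3-ol
Product: 2 (3S)-oct-1-yn-3-yl methanesulfonate
Conditions: MsCl, Et3N, CH2Cl2, −20 → 0 °C
Reagents that add atoms: methanesulfonyl chloride, CS(=O)(=O)Cl
Why: O-Sulfonylation of the secondary propargylic alcohol activates C3 for substitution and leaves its configuration untouched, because only the O–H bond reacts.

Step 2
Reactants: 2 (3S)-oct-1-yn-3-yl methanesulfonate; 3 dimethyl propanedioate
Product: 4 dimethyl 2-[(3S)-oct-1-yn-3-yl]propanedioate
Conditions: NaH, 3 (2.5 equiv), THF/DMSO, 0 → 50 °C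
Reagents that add atoms: none
Why: Malonic ester alkylation by SN2 displacement of the propargylic mesylate should proceed with inversion at C3 (the descriptor stays S because the priorities change), and the soft malonate anion is too weak a base to deprotonate the alkyne.

Step 3
Reactants: 4 dimethyl 2-[(3S)-oct-1-yn-3-yl]propanedioate
Product: 6 (3S)-3-ethynyloctanoic acid, via malonic acid 5 (not isolated)
Conditions: NaOH, MeOH/H2O, 60 °C; then HCl to pH 1, 100 °C
Reagents that add atoms: sodium hydroxide, [Na+].[OH-]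
Why: Saponification followed by thermal decarboxylation of the monosubstituted malonic acid (malonic ester synthesis) leaves one acetic acid arm, whose CH2 is the future C2, and does not touch the non-acidic C3 centre.

Step 4
Reactants: 7 (3R)-oct-1-en-3-ol; 8 (but-3-en-1-yloxy)(tert-butyl)dimethylsilane
Product: 9 (3E,5R)-1-[tert-butyl(dimethyl)silyl]oxydec-3-en-5-ol
Conditions: 8 (3 equiv), RuCl2(=CHPh)(H2IMes)(PCy3) (second-generation Grubbs catalyst, 5 mol %), CH2Cl2, 40 °C
Reagents that add atoms: none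
Why: Olefin cross-metathesis of the slowly homodimerising secondary allylic alcohol with an excess of the terminal alkene should give the E-disubstituted alkene, and the carbinol centre is not involved.

Step 5
Reactants: 6 (3S)-3-ethynyloctanoic acid; 9 (3E,5R)-1-[tert-butyl(dimethyl)silyl]oxydec-3-en-5-ol
Product: 10 [(3E,5R)-1-[tert-butyl(dimethyl)silyl]oxydec-3-en-5-yl] (3S)-3-ethynyloctanoate
Conditions: DCC, DMAP (cat.), CH2Cl2, 0 °C → rt
Reagents that add atoms: none
Why: Steglich esterification joins the two fragments under neutral carbodiimide conditions, and neither stereocentre is α to a carbonyl group, so none can epimerise.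

Step 6
Reactants: 10 [(3E,5R)-1-[tert-butyl(dimethyl)silyl]oxydec-3-en-5-yl] (3S)-3-ethynyloctanoate
Product: 13 (2S,3S,4E)-3-[2-[tert-butyl(dimethyl)silyl]oxyethyl]-2-[(3S)-oct-1-yn-3-yl]dec-4-enoic acid, via ketene acetal 11 (not isolated), via silyl ester 12 (not isolated)
Conditions: LiN(i-Pr)2 (2.3 equiv), THF/HMPA, −78 °C; Me3SiCl, −78 → 40 °C; K2CO3, MeOH, rt; aq. HCl to pH 3
Reagents that add atoms: none
Why: Ireland–Claisen rearrangement: LiN(i-Pr)2 in THF/HMPA should give the Z(O) enolate (the alkynyl C–H is lithiated and silylated as well and is freed again by the methanolic carbonate), and the chair transition state with the carbinol pentyl group equatorial transfers the (R) carbinol configuration to C2 and C1 (both S) and gives the E alkene of the heptenyl group.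

Step 7
Reactants: 13 (2S,3S,4E)-3-[2-[tert-butyl(dimethyl)silyl]oxyethyl]-2-[(3S)-oct-1-yn-3-yl]dec-4-enoic acid
Product: 14 (2S,3S)-3-[(E)-hept-1-enyl]-2-[(3S)-oct-1-yn-3-yl]pentanedioic acid
Conditions: CrO3, H2SO4, H2O, acetone, 0 °C
Reagents that add atoms: water, O
Why: Jones oxidation: the aqueous acid cleaves the primary silyl ether and the hexavalent chromium reagent oxidises the freed alcohol through the aldehyde hydrate to the acid that carries C6, without affecting the alkyne, the alkene or the stereocentres.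

Step 8
Reactants: 14 (2S,3S)-3-[(E)-hept-1-enyl]-2-[(3S)-oct-1-yn-3-yl]pentanedioic acid
Product: 15 dimethyl (2S,3S)-3-[(E)-hept-1-enyl]-2-[(3S)-oct-1-yn-3-yl]pentanedioate
Conditions: MeI, K2CO3, DMF, rt
Reagents that add atoms: iodomethane, CI
Why: SN2 O-methylation of the dicarboxylate by iodomethane under carbonate, which is too weak a base to enolise C2 or deprotonate the alkyne, gives the open-chain stereotriad as its dimethyl ester.

Step 9
Reactants: 15 dimethyl (2S,3S)-3-[(E)-hept-1-enyl]-2-[(3S)-oct-1-yn-3-yl]pentanedioate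
Product: 17 methyl (2S,3R)-5-[tert-butyl(dimethyl)silyl]oxy-3-[(E)-hept-1-enyl]-5-methoxy-2-[(3S)-oct-1-yn-3-yl]pent-4-enoate (ketene acetal geometry not controlled), via lithium acetylide 16 (not isolated)
Conditions: LiN(i-Pr)2 (2.2 equiv), THF, −78 °C; t-BuMe2SiCl (1.1 equiv), HMPA, −78 °C; cold aq. NaH2PO4/Na2HPO4 (pH 7), pentane
Reagents that add atoms: tert-butyl(chloro)dimethylsilane, CC(C)(C)[Si](C)(C)Cl
Why: Kinetic enolisation and O-silylation (Ireland-type silyl ketene acetal formation): the first equivalent of amide base removes the alkynyl proton, the second the unhindered C6–H rather than the C2–H flanked by two branched carbons, and the chlorosilane in HMPA should trap the enolate oxygen at −78 °C faster than the lithium acetylide, which is reprotonated on work-up.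

Step 10
Reactants: 17 methyl (2S,3R)-5-[tert-butyl(dimethyl)silyl]oxy-3-[(E)-hept-1-enyl]-5-methoxy-2-[(3S)-oct-1-yn-3-yl]pent-4-enoate
Product: 18 dimethyl (1S,2R,3R,4R)-2-[(E)-hept-1-enyl]-4-pentylcyclohex-5-ene-1,3-dicarboxylate
Conditions: W(CO)5(thf) (20 mol %, from W(CO)6, hν, THF), DABCO, H2O (3 equiv), THF, rt
Reagents that add atoms: none
Why: Proposed new method: W(CO)5(thf) binds the terminal alkyne and, helped by the amine, should rearrange it to the vinylidene W=C5=C4H–, whose electrophilic C5 is attacked by the ketene acetal carbon C6; water then protonates the alkenyl tungstate at C5 and takes the silyl group from the oxocarbenium ion, which gives the methyl ester and frees the catalyst. The closest known reaction is the W(CO)5(L)-catalysed endo cyclisation of ω-acetylenic silyl enol ethers of ketones to cyclohexenes; a silyl ketene acetal has not been shown as the nucleophile, but it is more nucleophilic at carbon and otherwise analogous. The single ring closes in the 6-endo-dig mode (C6 onto C5 across the chain C1–C2–C3–C4), which leaves C4=C5 inside the ring. The new stereocentre C6 is controlled by C1: in the chair-like transition state C1–H eclipses the ketene acetal (allylic 1,3-strain) and the heptenyl group points outward, so the ester should end up trans to heptenyl, which is also the more stable arrangement at this epimerisable centre. The step needs endo over 5-exo selectivity, which the vinylidene pathway and the four-atom spacing are expected to secure, and it needs C6 and not C2 as the nucleophile, which is fixed because only C6 carries the ketene acetal; the E alkene and the C2 ester are spectators.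

Step 11
Reactants: 18 dimethyl (1S,2R,3R,4R)-2-[(E)-hept-1-enyl]-4-pentylcyclohex-5-ene-1,3-dicarboxylate; 19 2-methylpropan-1-amine
Product: 20 (1S,2R,3R,4R)-2-[(E)-hept-1-enyl]-N1,N3-bis(2-methylpropyl)-4-pentylcyclohex-5-ene-1,3-dicarboxamide
Conditions: AlMe3 (6 equiv), 19 (6 equiv), toluene, 0 → 90 °C; aqueous work-up
Reagents that add atoms: none
Why: Aminolysis of both methyl esters by the dimethylaluminium amide formed from AlMe3 and the amine (Weinreb amidation) works on hindered esters without strong base, and C6 already holds the trans, more stable configuration.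

Compound list
1 | (3S)-oct-1-yn-3-ol | C#C[C@@H](O)CCCCC | starting material
2 | (3S)-oct-1-yn-3-yl methanesulfonate | C#C[C@@H](OS(C)(=O)=O)CCCCC | intermediate
3 | dimethyl propanedioate (dimethyl malonate) | COC(=O)CC(=O)OC | starting material
4 | dimethyl 2-[(3S)-oct-1-yn-3-yl]propanedioate | C#C[C@@H](CCCCC)C(C(=O)OC)C(=O)OC | intermediate
5 | 2-[(3S)-oct-1-yn-3-yl]propanedioic acid | C#C[C@@H](CCCCC)C(C(=O)O)C(=O)O | intermediate
6 | (3S)-3-ethynyloctanoic acid | C#C[C@@H](CCCCC)CC(=O)O | intermediate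
7 | (3R)-oct-1-en-3-ol | C=C[C@H](O)CCCCC | starting material
8 | (but-3-en-1-yloxy)(tert-butyl)dimethylsilane | C=CCCO[Si](C)(C)C(C)(C)C | starting material
9 | (3E,5R)-1-[tert-butyl(dimethyl)silyl]oxydec-3-en-5-ol | CCCCC[C@@H](O)/C=C/CCO[Si](C)(C)C(C)(C)C | intermediate
10 | [(3E,5R)-1-[tert-butyl(dimethyl)silyl]oxydec-3-en-5-yl] (3S)-3-ethynyloctanoate | C#C[C@@H](CCCCC)CC(=O)O[C@H](CCCCC)/C=C/CCO[Si](C)(C)C(C)(C)C | intermediate
11 | (1Z,3S)-1-[(3E,5R)-1-[tert-butyl(dimethyl)silyl]oxydec-3-en-5-yl]oxy-1-trimethylsilyloxy-3-(2-trimethylsilylethynyl)oct-1-ene | C[Si](C)(C)C#C[C@@H](CCCCC)/C=C(\O[Si](C)(C)C)O[C@H](CCCCC)/C=C/CCO[Si](C)(C)C(C)(C)C | intermediate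
12 | trimethylsilyl (2S,3S,4E)-3-[2-[tert-butyl(dimethyl)silyl]oxyethyl]-2-[(3S)-1-trimethylsilyloct-1-yn-3-yl]dec-4-enoate | C[Si](C)(C)C#C[C@@H](CCCCC)[C@@H](C(=O)O[Si](C)(C)C)[C@H](/C=C/CCCCC)CCO[Si](C)(C)C(C)(C)C | intermediate
13 | (2S,3S,4E)-3-[2-[tert-butyl(dimethyl)silyl]oxyethyl]-2-[(3S)-oct-1-yn-3-yl]dec-4-enoic acid | C#C[C@@H](CCCCC)[C@@H](C(=O)O)[C@H](/C=C/CCCCC)CCO[Si](C)(C)C(C)(C)C | intermediate
14 | (2S,3S)-3-[(E)-hept-1-enyl]-2-[(3S)-oct-1-yn-3-yl]pentanedioic acid | C#C[C@@H](CCCCC)[C@@H](C(=O)O)[C@H](/C=C/CCCCC)CC(=O)O | intermediate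
15 | dimethyl (2S,3S)-3-[(E)-hept-1-enyl]-2-[(3S)-oct-1-yn-3-yl]pentanedioate | C#C[C@@H](CCCCC)[C@@H](C(=O)OC)[C@H](/C=C/CCCCC)CC(=O)OC | intermediate
16 | lithium acetylide of 17 (C-lithiated at the alkyne terminus) | [Li]C#C[C@@H](CCCCC)[C@@H](C(=O)OC)[C@H](/C=C/CCCCC)C=C(OC)O[Si](C)(C)C(C)(C)C | intermediate
17 | methyl (2S,3R)-5-[tert-butyl(dimethyl)silyl]oxy-3-[(E)-hept-1-enyl]-5-methoxy-2-[(3S)-oct-1-yn-3-yl]pent-4-enoate | C#C[C@@H](CCCCC)[C@@H](C(=O)OC)[C@H](/C=C/CCCCC)C=C(OC)O[Si](C)(C)C(C)(C)C | intermediate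
18 | dimethyl (1S,2R,3R,4R)-2-[(E)-hept-1-enyl]-4-pentylcyclohex-5-ene-1,3-dicarboxylate | CCCCC/C=C/[C@H]1[C@H](C(=O)OC)[C@H](CCCCC)C=C[C@@H]1C(=O)OC | intermediate
19 | 2-methylpropan-1-amine (isobutylamine) | CC(C)CN | starting material
20 | (1S,2R,3R,4R)-2-[(E)-hept-1-enyl]-N1,N3-bis(2-methylpropyl)-4-pentylcyclohex-5-ene-1,3-dicarboxamide | CCCCC/C=C/[C@H]1[C@H](C(=O)NCC(C)C)[C@H](CCCCC)C=C[C@@H]1C(=O)NCC(C)C | target

Total step count: 11. Longest linear sequence: 10 steps (steps 1–3 and 5–11, from 1); step 4 is a one-step side branch.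

Steps most likely to fail

Step 10 (the labelled step). The ketene acetal may attack the internal alkyne carbon (5-exo closure), or it may lose its silyl group to water before the C–C bond forms. The fallback uses established chemistry, sets out from 15 and returns at 18. Iodination of the alkyne terminus (N-iodosuccinimide, AgNO3 cat., acetone) should give dimethyl (2S,3S)-3-[(E)-hept-1-enyl]-2-[(3S)-1-iodooct-1-yn-3-yl]pentanedioate F1. Cis-selective diimide reduction (2-nitrobenzenesulfonylhydrazide, Et3N, THF/i-PrOH) should give dimethyl (2S,3S)-3-[(E)-hept-1-enyl]-2-[(1Z,3S)-1-iodooct-1-en-3-yl]pentanedioate F2. Palladium-catalysed intramolecular α-alkenylation of the C6 ester enolate (LiN(SiMe3)2, Pd2(dba)3, P(t-Bu)3, toluene, rt) would then form the same C5–C6 bond with retention of the Z alkene and give 18.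

Step 9. The lithium acetylide may be silylated at carbon, C2 may be enolised with loss of that stereocentre, or the ketene acetal may hydrolyse during the aqueous quench. The fallback sets out from 13 and returns at 18; it makes the nucleophile by soft enolisation at the aldehyde oxidation level, where no strong base meets the alkyne.
- Methylation of 13 (MeI, K2CO3, DMF) should give methyl (2S,3S,4E)-3-[2-[tert-butyl(dimethyl)silyl]oxyethyl]-2-[(3S)-oct-1-yn-3-yl]dec-4-enoate F3.
- HF·pyridine in THF should remove the silyl ether to give methyl (2S,3S,4E)-3-(2-hydroxyethyl)-2-[(3S)-oct-1-yn-3-yl]dec-4-enoate F4, which is oxidised without delay.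
- Dess–Martin periodinane should give methyl (2S,3S,4E)-2-[(3S)-oct-1-yn-3-yl]-3-(2-oxoethyl)dec-4-enoate F5.
- i-Pr3SiOTf and Et3N in CH2Cl2 should give methyl (2S,3R,4E)-2-[(3S)-oct-1-yn-3-yl]-3-[2-tri(propan-2-yl)silyloxyethenyl]dec-4-enoate F6 without touching the ester or the alkyne.
- The tungsten-catalysed 6-endo closure under the conditions of step 10, here on a silyl enol ether (the nucleophile class for which it is established), should give methyl (1R,2R,3S,6R)-3-formyl-2-[(E)-hept-1-enyl]-6-pentylcyclohex-4-ene-1-carboxylate F7.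
- Buffered chlorite oxidation (NaClO2, NaH2PO4, 2-methylbut-2-ene, t-BuOH/H2O) should give (1S,4R,5R,6R)-6-[(E)-hept-1-enyl]-5-methoxycarbonyl-4-pentylcyclohex-2-ene-1-carboxylic acid F8, and methylation (MeI, K2CO3, DMF) gives 18.

Step 6. Z(O) selectivity in the HMPA-mediated enolisation may be incomplete, or some material may pass through a boat transition state; either erodes the C1/C2 relationship, and the C3 centre next to the enolate may add a mismatched facial bias. The fallback sets out from 1, uses acid 6 and returns at 13; it pairs a Z allylic alcohol with the E(O) enolate, which forms with higher selectivity in THF alone and whose chair is enforced by allylic strain.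
- Double deprotonation of 1 (n-BuLi, 2 equiv, THF/HMPA) and opening of oxirane should give (5S)-dec-3-yne-1,5-diol F9.
- Semi-hydrogenation (H2, Pd/CaCO3 poisoned with Pb(OAc)2, quinoline, EtOAc) should give (3Z,5S)-dec-3-ene-1,5-diol F10.
- Selective silylation of the primary hydroxyl (t-BuMe2SiCl, imidazole, CH2Cl2, 0 °C) should give (3Z,5S)-1-[tert-butyl(dimethyl)silyl]oxydec-3-en-5-ol F11.
- Steglich esterification with 6 (DCC, DMAP) should give [(3Z,5S)-1-[tert-butyl(dimethyl)silyl]oxydec-3-en-5-yl] (3S)-3-ethynyloctanoate F12.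
- Enolisation with LiN(i-Pr)2 in THF at −78 °C and silylation with Me3SiCl should give (1E,3S)-1-[(3Z,5S)-1-[tert-butyl(dimethyl)silyl]oxydec-3-en-5-yl]oxy-1-trimethylsilyloxy-3-(2-trimethylsilylethynyl)oct-1-ene F13, which rearranges to the same silyl ester 12 and, after K2CO3/MeOH, gives 13.

Further compounds
F1 | step 10 | dimethyl (2S,3S)-3-[(E)-hept-1-enyl]-2-[(3S)-1-iodooct-1-yn-3-yl]pentanedioate | IC#C[C@@H](CCCCC)[C@@H](C(=O)OC)[C@H](/C=C/CCCCC)CC(=O)OC
F2 | step 10 | dimethyl (2S,3S)-3-[(E)-hept-1-enyl]-2-[(1Z,3S)-1-iodooct-1-en-3-yl]pentanedioate | I/C=C\[C@@H](CCCCC)[C@@H](C(=O)OC)[C@H](/C=C/CCCCC)CC(=O)OC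
F3 | step 9 | methyl (2S,3S,4E)-3-[2-[tert-butyl(dimethyl)silyl]oxyethyl]-2-[(3S)-oct-1-yn-3-yl]dec-4-enoate | C#C[C@@H](CCCCC)[C@@H](C(=O)OC)[C@H](/C=C/CCCCC)CCO[Si](C)(C)C(C)(C)C
F4 | step 9 | methyl (2S,3S,4E)-3-(2-hydroxyethyl)-2-[(3S)-oct-1-yn-3-yl]dec-4-enoate | C#C[C@@H](CCCCC)[C@@H](C(=O)OC)[C@H](/C=C/CCCCC)CCO
F5 | step 9 | methyl (2S,3S,4E)-2-[(3S)-oct-1-yn-3-yl]-3-(2-oxoethyl)dec-4-enoate | C#C[C@@H](CCCCC)[C@@H](C(=O)OC)[C@H](/C=C/CCCCC)CC=O
F6 | step 9 | methyl (2S,3R,4E)-2-[(3S)-oct-1-yn-3-yl]-3-[2-tri(propan-2-yl)silyloxyethenyl]dec-4-enoate | C#C[C@@H](CCCCC)[C@@H](C(=O)OC)[C@H](/C=C/CCCCC)C=CO[Si](C(C)C)(C(C)C)C(C)C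
F7 | step 9 | methyl (1R,2R,3S,6R)-3-formyl-2-[(E)-hept-1-enyl]-6-pentylcyclohex-4-ene-1-carboxylate | CCCCC/C=C/[C@H]1[C@H](C(=O)OC)[C@H](CCCCC)C=C[C@@H]1C=O
F8 | step 9 | (1S,4R,5R,6R)-6-[(E)-hept-1-enyl]-5-methoxycarbonyl-4-pentylcyclohex-2-ene-1-carboxylic acid | CCCCC/C=C/[C@H]1[C@H](C(=O)OC)[C@H](CCCCC)C=C[C@@H]1C(=O)O
F9 | step 6 | (5S)-dec-3-yne-1,5-diol | CCCCC[C@H](O)C#CCCO
F10 | step 6 | (3Z,5S)-dec-3-ene-1,5-diol | CCCCC[C@H](O)/C=C\CCO
F11 | step 6 | (3Z,5S)-1-[tert-butyl(dimethyl)silyl]oxydec-3-en-5-ol | CCCCC[C@H](O)/C=C\CCO[Si](C)(C)C(C)(C)C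
F12 | step 6 | [(3Z,5S)-1-[tert-butyl(dimethyl)silyl]oxydec-3-en-5-yl] (3S)-3-ethynyloctanoate | C#C[C@@H](CCCCC)CC(=O)O[C@@H](CCCCC)/C=C\CCO[Si](C)(C)C(C)(C)C
F13 | step 6 | (1E,3S)-1-[(3Z,5S)-1-[tert-butyl(dimethyl)silyl]oxydec-3-en-5-yl]oxy-1-trimethylsilyloxy-3-(2-trimethylsilylethynyl)oct-1-ene | C[Si](C)(C)C#C[C@@H](CCCCC)/C=C(/O[Si](C)(C)C)O[C@@H](CCCCC)/C=C\CCO[Si](C)(C)C(C)(C)C
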